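**Assumptions.** The SMILES is read as the (6S,7R) isomer with an E-acrylic acid. Locants C1–C8a in the text are the 1H-isochromene locants of the target (C6 carries the ester, C7 the methyl carbinol, C8 the ketone). "ArCO2" stands for 4-methoxy-6-methyl-2,2-diphenyl-1,3-benzodioxole-5-carboxylate, the acyl part of acid 5. The route has not been run; selectivities quoted are expectations from analogous reactions.

**Retrosynthetic overview**
1. Final acidolysis frees the catechol and the acrylic acid; the pyran (ring B) is closed last, from a 2-formyl-3-alkynyl cyclohexenone by silver-catalysed 6-endo cyclisation to a pyrylium and hydride transfer.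
2. The enal comes from α-formylation and DDQ dehydrogenation of a β-alkynyl ketone; the alkyne replaces the isopropenyl group of carvone by radical dealkenylative alkynylation, and a Sonogashira coupling adds the acrylate.
3. The ester C–O bond and the C6/C7 stereochemistry are set together by Ti(OiPr)4-mediated trans-diaxial opening of cis-carveol epoxide with the intact hindered aryl acid, instead of acylating a hindered alcohol.
4. Ring A is the ring of (S)-carvone (Luche reduction, hydroxyl-directed epoxidation); the isopropenyl stereocentre steers steps 6–8 and is then traded away. Order: ring A (chiral pool), aryl ester, ring B.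
5. The aryl acid comes from 2,3,4-trimethoxy-6-methylbenzaldehyde (BBr3, 3,4-diphenylmethylene ketal, 2-O-methylation, Pinnick oxidation).

**Route**

Step 1
Reactants: 1 2,3,4-trimethoxy-6-methylbenzaldehyde
Product: 2 2,3,4-trihydroxy-6-methylbenzaldehyde
Conditions: BBr3 (4 equiv), CH2Cl2, −78 °C to rt; H2O
Reagents that add atoms: none
Why: Exhaustive Lewis-acid cleavage of the three aryl methyl ethers (BBr3 demethylation), which the aromatic aldehyde survives.

Step 2
Reactants: 2 2,3,4-trihydroxy-6-methylbenzaldehyde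
Product: 3 4-hydroxy-6-methyl-2,2-diphenyl-1,3-benzodioxole-5-carbaldehyde
Conditions: Ph2CCl2 (1.3 equiv), Ph2O, 175 °C, 1 h
Reagents that add atoms: dichlorodiphenylmethane, ClC(Cl)(c1ccccc1)c1ccccc1
Why: Thermal catechol ketalisation closes the five-membered ring on the 3,4-diol because the 2-hydroxyl is held in a hydrogen bond to the ortho formyl group, so the three phenols are differentiated in one step.

Step 3
Reactants: 3 4-hydroxy-6-methyl-2,2-diphenyl-1,3-benzodioxole-5-carbaldehyde
Product: 4 4-methoxy-6-methyl-2,2-diphenyl-1,3-benzodioxole-5-carbaldehyde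
Conditions: MeI, K2CO3, DMF, rt
Reagents that add atoms: iodomethane, CI
Why: Williamson O-methylation of the one remaining phenol.

Step 4
Reactants: 4 4-methoxy-6-methyl-2,2-diphenyl-1,3-benzodioxole-5-carbaldehyde
Product: 5 4-methoxy-6-methyl-2,2-diphenyl-1,3-benzodioxole-5-carboxylic acid
Conditions: NaClO2, NaH2PO4, 2-methylbut-2-ene, t-BuOH/H2O, rt
Reagents that add atoms: NaClO2, [Na+].[O-]Cl=O
Why: Pinnick oxidation of the hindered electron-rich aldehyde, with 2-methylbut-2-ene trapping HOCl so the ring is not chlorinated.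

Step 5
Reactants: 6 (E)-3-iodoprop-2-enoic acid
Product: 7 tert-butyl (E)-3-iodoprop-2-enoate
Conditions: tert-butyl 2,2,2-trichloroacetimidate, BF3·OEt2 (cat.), CH2Cl2/cyclohexane, rt
Reagents that add atoms: tert-butyl 2,2,2-trichloroacetimidate, CC(C)(C)OC(=N)C(Cl)(Cl)Cl
Why: Acid-catalysed imidate tert-butylation of the carboxylic acid, which leaves the E-vinyl iodide untouched.

Step 6
Reactants: 8 (S)-(+)-carvone
Product: 9 (1S,5S)-2-methyl-5-(prop-1-en-2-yl)cyclohex-2-en-1-ol (cis-carveol)
Conditions: NaBH4, CeCl3·7H2O, MeOH, −78 to 0 °C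
Reagents that add atoms: none
Why: Luche 1,2-reduction of the enone is known to give the cis-carveol, so the new carbinol centre (S) has its hydroxyl cis to the isopropenyl group.

Step 7
Reactants: 9 (1S,5S)-cis-carveol
Product: 10 (1S,2S,4R,6R)-1-methyl-4-(prop-1-en-2-yl)-7-oxabicyclo[4.1.0]heptan-2-ol
Conditions: VO(acac)2 (2 mol %), t-BuOOH, CH2Cl2, 0 °C to rt
Reagents that add atoms: tert-butyl hydroperoxide, CC(C)(C)OO
Why: Hydroxyl-directed vanadium-catalysed allylic-alcohol epoxidation delivers oxygen syn to the hydroxyl (and so syn to isopropenyl) and ignores the isolated isopropenyl alkene.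

Step 8
Reactants: 10 the epoxy alcohol; 5 the aryl acid
Product: 11 (1S,2S,3S,5R)-2,3-dihydroxy-2-methyl-5-(prop-1-en-2-yl)cyclohexyl ArCO2 ester (ester oxygen trans to both hydroxyls and to isopropenyl)
Conditions: 5 (1.3 equiv), Ti(OiPr)4 (1.5 equiv), CH2Cl2, rt, 24–48 h; aq. tartaric acid
Reagents that add atoms: none
Why: Caron–Sharpless-type titanium-mediated opening of a 2,3-epoxy alcohol by a carboxylic acid (here extended to a cyclic trisubstituted epoxide): the chelate directs the carboxylate to the secondary C-3 anti to the epoxide oxygen, trans-diaxially (Fürst–Plattner) with isopropenyl equatorial, so the ester bond, the C6 centre (by inversion) and the C7 tertiary alcohol are fixed at once and the 2,6-disubstituted acid acts as an O-nucleophile, not as an acyl donor.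

Step 9
Reactants: 11 the diol ester
Product: 12 (1S,2R,5S)-2-hydroxy-2-methyl-3-oxo-5-(prop-1-en-2-yl)cyclohexyl ArCO2 ester
Conditions: Dess–Martin periodinane, CH2Cl2, 0 °C to rt
Reagents that add atoms: none
Why: Dess–Martin oxidation of the only secondary alcohol gives the α-hydroxy ketone, while the tertiary alcohol and the hindered ester are inert.

Step 10
Reactants: 12 the isopropenyl ketone
Product: 14 (1S,2R)-2-hydroxy-2-methyl-3-oxo-5-[(triisopropylsilyl)ethynyl]cyclohexyl ArCO2 ester (C5 epimers), via methoxy hydroperoxide 13 (not isolated)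
Conditions: O3, MeOH/CH2Cl2, −78 °C, N2 purge; then iPr3Si–C≡C–SO2Ph (2 equiv), FeSO4·7H2O (20 mol %), L-ascorbic acid (2 equiv), 0 °C to rt
Reagents that add atoms: triisopropyl[(phenylsulfonyl)ethynyl]silane, CC(C)[Si](C#CS(=O)(=O)c1ccccc1)(C(C)C)C(C)C; ozone, [O-][O+]=O, and methanol, CO (the atoms of these two stand in 13 only)
Why: Dealkenylative alkynylation (ozonolysis in methanol, FeSO4/ascorbate reduction of the hydroperoxide, β-scission with loss of methyl acetate, trapping of the ring radical by the alkynyl sulfone with loss of a sulfonyl radical) trades the isopropenyl group that steered steps 6–8 for the alkyne, and the C5 epimer mixture does not matter because this carbon becomes sp2 in step 13.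

Step 11
Reactants: 14 the silyl alkyne; 7 tert-butyl (E)-3-iodoprop-2-enoate
Product: 16 (1S,2R)-5-[(3E)-5-tert-butoxy-5-oxopent-3-en-1-yn-1-yl]-2-hydroxy-2-methyl-3-oxocyclohexyl ArCO2 ester (C5 epimers), via terminal alkyne 15 (not isolated)
Conditions: Bu4NF, THF, 0 °C; then 7 (1.2 equiv), Pd(PPh3)2Cl2 (5 mol %), CuI (10 mol %), Et3N, rt
Reagents that add atoms: none
Why: Fluoride desilylation followed by Sonogashira coupling, which retains the E geometry of the vinyl iodide, installs the whole enyne ester side chain while no enone is yet present that could eliminate the C6 ester.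

Step 12
Reactants: 16 the enyne ester ketone
Product: 17 (1S,2R,4Z)-5-[(3E)-5-tert-butoxy-5-oxopent-3-en-1-yn-1-yl]-2-hydroxy-4-(hydroxymethylidene)-2-methyl-3-oxocyclohexyl ArCO2 ester (C5 epimers; chelated enol of the 4-formyl ketone)
Conditions: LiN(SiMe3)2 (2.5 equiv), THF, −78 °C; HCO2CH2CF3 (1.3 equiv); cold 1 M HCl
Reagents that add atoms: 2,2,2-trifluoroethyl formate, O=COCC(F)(F)F
Why: Claisen-type C-formylation of the only ketone enolate that can form (the other α-carbon is quaternary) with a highly reactive formate at −78 °C, where the hindered tertiary lithium alkoxide and the 2,6-disubstituted benzoate do not react.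

Step 13
Reactants: 17 the hydroxymethylene ketone
Product: 18 (1S,2R)-5-[(3E)-5-tert-butoxy-5-oxopent-3-en-1-yn-1-yl]-4-formyl-2-hydroxy-2-methyl-3-oxocyclohex-4-en-1-yl ArCO2 ester
Conditions: DDQ (1.1 equiv), 1,4-dioxane, rt, 15 min; filter and use at once
Reagents that add atoms: none
Why: DDQ dehydrogenation of a 2-hydroxymethylene ketone (hydride abstraction from the tertiary propargylic C–H, then proton loss) gives the 2-formyl enone with the only regiochemistry available and under acidic conditions that do not eliminate the C6 ester.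

Step 14
Reactants: 18 the 2-formyl-3-alkynyl enone
Product: 20 (6S,7R)-3-[(1E)-3-tert-butoxy-3-oxoprop-1-en-1-yl]-7-hydroxy-7-methyl-8-oxo-5,6,7,8-tetrahydro-1H-isochromen-6-yl ArCO2 ester, via argentated pyrylium triflate 19 (not isolated)
Conditions: AgOTf (10 mol %), diethyl 2,6-dimethyl-1,4-dihydropyridine-3,5-dicarboxylate (Hantzsch ester, 1.2 equiv), 4 Å MS, CH2Cl2, 0 °C to rt, dark
Reagents that add atoms: AgOTf, [Ag+].[O-]S(=O)(=O)C(F)(F)F (its atoms stand in 19 only)
Why: Proposed new method: the formyl oxygen adds 6-endo to the silver-activated alkyne to give an aromatic 3-acylpyrylium (C4-argentated), the Hantzsch ester delivers hydride to the unsubstituted C1 and the resulting pyridinium protonates the C–Ag bond, which is the reductive cycloisomerisation known for ortho-alkynyl benzaldehydes and aryl ketones (1H-isochromene synthesis) carried over to a 2-alkynyl cyclohexenecarbaldehyde, with non-basic reagents throughout.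

Step 15
Reactants: 20 the protected target
Product: 21 (2E)-3-[(6S,7R)-6-[(3,4-dihydroxy-2-methoxy-6-methylbenzoyl)oxy]-7-hydroxy-7-methyl-8-oxo-5,6,7,8-tetrahydro-1H-isochromen-3-yl]prop-2-enoic acid (CNP0446308.1)
Conditions: TFA/CH2Cl2/H2O (10:10:1), degassed, 0 °C to rt
Reagents that add atoms: none
Why: Acidolysis cleaves the diphenylmethylene ketal (to benzophenone) and the tert-butyl ester (to isobutene) in one operation, while the vinylogous-ester pyran, the hindered aryl ester and the tertiary alcohol tolerate acid and no base is present to eliminate the C6 ester.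

**Compound list**
1 | 2,3,4-trimethoxy-6-methylbenzaldehyde | COc1c(C=O)c(C)cc(OC)c1OC | starting material
2 | 2,3,4-trihydroxy-6-methylbenzaldehyde | Oc1c(C=O)c(C)cc(O)c1O | intermediate
3 | 4-hydroxy-6-methyl-2,2-diphenyl-1,3-benzodioxole-5-carbaldehyde | Oc1c(C=O)c(C)cc2OC(c3ccccc3)(c3ccccc3)Oc12 | intermediate
4 | 4-methoxy-6-methyl-2,2-diphenyl-1,3-benzodioxole-5-carbaldehyde | COc1c(C=O)c(C)cc2OC(c3ccccc3)(c3ccccc3)Oc12 | intermediate
5 | 4-methoxy-6-methyl-2,2-diphenyl-1,3-benzodioxole-5-carboxylic acid | COc1c(C(=O)O)c(C)cc2OC(c3ccccc3)(c3ccccc3)Oc12 | intermediate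
6 | (E)-3-iodoprop-2-enoic acid | OC(=O)/C=C/I | starting material
7 | tert-butyl (E)-3-iodoprop-2-enoate | CC(C)(C)OC(=O)/C=C/I | intermediate
8 | (S)-(+)-carvone, (5S)-2-methyl-5-(prop-1-en-2-yl)cyclohex-2-en-1-one | CC1=CC[C@H](C(C)=C)CC1=O | starting material
9 | (1S,5S)-2-methyl-5-(prop-1-en-2-yl)cyclohex-2-en-1-ol (cis-carveol) | CC1=CC[C@H](C(C)=C)C[C@@H]1O | intermediate
10 | (1S,2S,4R,6R)-1-methyl-4-(prop-1-en-2-yl)-7-oxabicyclo[4.1.0]heptan-2-ol (epoxide oxygen syn to OH and to isopropenyl) | [C@@H]12C[C@H](C(C)=C)C[C@H](O)[C@]1(C)O2 | intermediate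
11 | (1S,2S,3S,5R)-2,3-dihydroxy-2-methyl-5-(prop-1-en-2-yl)cyclohexyl 4-methoxy-6-methyl-2,2-diphenyl-1,3-benzodioxole-5-carboxylate | COc1c(C(=O)O[C@H]4C[C@H](C(C)=C)C[C@H](O)[C@]4(C)O)c(C)cc2OC(c3ccccc3)(c3ccccc3)Oc12 | intermediate
12 | (1S,2R,5S)-2-hydroxy-2-methyl-3-oxo-5-(prop-1-en-2-yl)cyclohexyl 4-methoxy-6-methyl-2,2-diphenyl-1,3-benzodioxole-5-carboxylate | COc1c(C(=O)O[C@H]4C[C@H](C(C)=C)CC(=O)[C@]4(C)O)c(C)cc2OC(c3ccccc3)(c3ccccc3)Oc12 | intermediate
13 | (1S,2R,5S)-5-(1-hydroperoxy-1-methoxyethyl)-2-hydroxy-2-methyl-3-oxocyclohexyl 4-methoxy-6-methyl-2,2-diphenyl-1,3-benzodioxole-5-carboxylate (epimers at the peroxy carbon) | COc1c(C(=O)O[C@H]4C[C@H](C(C)(OC)OO)CC(=O)[C@]4(C)O)c(C)cc2OC(c3ccccc3)(c3ccccc3)Oc12 | intermediate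
14 | (1S,2R)-2-hydroxy-2-methyl-3-oxo-5-[(triisopropylsilyl)ethynyl]cyclohexyl 4-methoxy-6-methyl-2,2-diphenyl-1,3-benzodioxole-5-carboxylate (C5 epimers) | COc1c(C(=O)O[C@H]4CC(C#C[Si](C(C)C)(C(C)C)C(C)C)CC(=O)[C@]4(C)O)c(C)cc2OC(c3ccccc3)(c3ccccc3)Oc12 | intermediate
15 | (1S,2R)-5-ethynyl-2-hydroxy-2-methyl-3-oxocyclohexyl 4-methoxy-6-methyl-2,2-diphenyl-1,3-benzodioxole-5-carboxylate (C5 epimers) | COc1c(C(=O)O[C@H]4CC(C#C)CC(=O)[C@]4(C)O)c(C)cc2OC(c3ccccc3)(c3ccccc3)Oc12 | intermediate
16 | (1S,2R)-5-[(3E)-5-tert-butoxy-5-oxopent-3-en-1-yn-1-yl]-2-hydroxy-2-methyl-3-oxocyclohexyl 4-methoxy-6-methyl-2,2-diphenyl-1,3-benzodioxole-5-carboxylate (C5 epimers) | COc1c(C(=O)O[C@H]4CC(C#C/C=C/C(=O)OC(C)(C)C)CC(=O)[C@]4(C)O)c(C)cc2OC(c3ccccc3)(c3ccccc3)Oc12 | intermediate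
17 | (1S,2R,4Z)-5-[(3E)-5-tert-butoxy-5-oxopent-3-en-1-yn-1-yl]-2-hydroxy-4-(hydroxymethylidene)-2-methyl-3-oxocyclohexyl 4-methoxy-6-methyl-2,2-diphenyl-1,3-benzodioxole-5-carboxylate (C5 epimers) | COc1c(C(=O)O[C@H]4CC(C#C/C=C/C(=O)OC(C)(C)C)/C(=C/O)C(=O)[C@]4(C)O)c(C)cc2OC(c3ccccc3)(c3ccccc3)Oc12 | intermediate
18 | (1S,2R)-5-[(3E)-5-tert-butoxy-5-oxopent-3-en-1-yn-1-yl]-4-formyl-2-hydroxy-2-methyl-3-oxocyclohex-4-en-1-yl 4-methoxy-6-methyl-2,2-diphenyl-1,3-benzodioxole-5-carboxylate | COc1c(C(=O)O[C@H]4CC(C#C/C=C/C(=O)OC(C)(C)C)=C(C=O)C(=O)[C@]4(C)O)c(C)cc2OC(c3ccccc3)(c3ccccc3)Oc12 | intermediate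
19 | (6S,7R)-4-argentio-3-[(1E)-3-tert-butoxy-3-oxoprop-1-en-1-yl]-7-hydroxy-7-methyl-8-oxo-6-(ArCO2)-5,6,7,8-tetrahydroisochromenylium trifluoromethanesulfonate | COc1c(C(=O)O[C@H]4Cc5c(c[o+]c(/C=C/C(=O)OC(C)(C)C)c5[Ag])C(=O)[C@]4(C)O)c(C)cc2OC(c3ccccc3)(c3ccccc3)Oc12.[O-]S(=O)(=O)C(F)(F)F | intermediate
20 | (6S,7R)-3-[(1E)-3-tert-butoxy-3-oxoprop-1-en-1-yl]-7-hydroxy-7-methyl-8-oxo-5,6,7,8-tetrahydro-1H-isochromen-6-yl 4-methoxy-6-methyl-2,2-diphenyl-1,3-benzodioxole-5-carboxylate | COc1c(C(=O)O[C@H]4CC5=C(COC(/C=C/C(=O)OC(C)(C)C)=C5)C(=O)[C@]4(C)O)c(C)cc2OC(c3ccccc3)(c3ccccc3)Oc12 | intermediate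
21 | (2E)-3-[(6S,7R)-6-[(3,4-dihydroxy-2-methoxy-6-methylbenzoyl)oxy]-7-hydroxy-7-methyl-8-oxo-5,6,7,8-tetrahydro-1H-isochromen-3-yl]prop-2-enoic acid | COc1c(O)c(O)cc(C)c1C(=O)O[C@H]1CC2=C(COC(/C=C/C(=O)O)=C2)C(=O)[C@]1(C)O | target

**Totals.** 15 steps in all. The longest linear sequence is 12 steps (steps 1–4, then 8–15); from carvone it is 10 steps (6–15).

**Three steps most likely to fail, with fallbacks**

Step 8, the titanium-mediated opening, could give isopropoxide transfer, attack at the tertiary carbon or a sluggish reaction with the electron-rich hindered acid. The fallback sets out from 10: oxidise it with Dess–Martin periodinane to the epoxy ketone F1, then open F1 with the caesium salt of 5 (Cs2CO3, DMF, 60 °C). The carbonyl group now forbids ionisation at the tertiary α-carbon, so the carboxylate attacks the β-carbon in a plain SN2, trans-diaxial reaction with isopropenyl equatorial. This gives 12 directly, where the route is rejoined.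

Step 10, the dealkenylative alkynylation, could fail through ozone damage to the electron-rich arene or poor radical trapping. The fallback sets out from 12: the same ozonolysis in methanol gives 13, which is treated with FeSO4·7H2O and Cu(OAc)2 (dealkenylative alkene formation by radical oxidation) to give the cyclohexenone F2. Rhodium-catalysed conjugate addition of (triisopropylsilyl)acetylene to F2 ([Rh(OAc)(C2H4)2]2, DTBM-segphos, dioxane, 80 °C, no base) then gives 14, where the route is rejoined.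

Step 14, the reductive cycloisomerisation, could fail because the Hantzsch ester reduces the alkylidene dicarbonyl C=C of 18 before cyclisation (which would lead on to a furan), or because hydride adds at the wrong pyrylium position. The fallback sets out from 18: reduce only the aldehyde (NaBH4, EtOH/CH2Cl2, −78 °C) to the allylic alcohol F3, then close the pyran by gold-catalysed 6-endo hydroalkoxylation of F3 (Ph3PAuNTf2, CH2Cl2, rt), the ketone polarising the alkyne for attack at its distal carbon. This gives 20, where the route is rejoined.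

**Further compounds**
F1 | step 8 | (1R,4S,6R)-1-methyl-4-(prop-1-en-2-yl)-7-oxabicyclo[4.1.0]heptan-2-one | [C@@H]12C[C@H](C(C)=C)CC(=O)[C@]1(C)O2
F2 | step 10 | (1S,2R)-2-hydroxy-2-methyl-3-oxocyclohex-4-en-1-yl 4-methoxy-6-methyl-2,2-diphenyl-1,3-benzodioxole-5-carboxylate | COc1c(C(=O)O[C@H]4CC=CC(=O)[C@]4(C)O)c(C)cc2OC(c3ccccc3)(c3ccccc3)Oc12
F3 | step 14 | (1S,2R)-5-[(3E)-5-tert-butoxy-5-oxopent-3-en-1-yn-1-yl]-2-hydroxy-4-(hydroxymethyl)-2-methyl-3-oxocyclohex-4-en-1-yl 4-methoxy-6-methyl-2,2-diphenyl-1,3-benzodioxole-5-carboxylate | COc1c(C(=O)O[C@H]4CC(C#C/C=C/C(=O)OC(C)(C)C)=C(CO)C(=O)[C@]4(C)O)c(C)cc2OC(c3ccccc3)(c3ccccc3)Oc12
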